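**Plan**

- Rings: A = orsellinyl ring; B = benzenoid ring and C = quinone ring of the naphthoquinone (C1=O, C2–OH, C3–H, C4=O; C5–OH peri to C4); D = pyranone.
- Enabling feature: ring C is the enol of a 1,2,4-trione and exceeds a benzo-fused cyclopentane-1,2,3-trione only by the C3 methine. After the four O–CH3 bonds, the retrosynthesis therefore cuts C2–C3 and C3–C4 and removes C3.
- Further cuts: the two C=O groups beside the indanone carbonyl (back to an indan-1-one), the ring B–CH2 bond to ring D (aryl triflate + pyranonylmethylzinc), the ring B–CO bond to ring A (aryllithium + aldehyde), and the indanone acyl–aryl bond (Friedel–Crafts).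
- Forward: the five-membered ring is closed on ring B first and its two oxygens are differentiated. Ring A is joined at C6 by directed lithiation and preformed ring D by Negishi coupling. The five-membered ring is oxidised to the trione, ring C arises last by one-carbon enlargement, and global demethylation ends the route.
- Stereochemistry: the target has no stereocentre; the carbinol centres of steps 5 and 6 are formed unselectively and are erased by oxidation in step 7.

Key step: step 13

Remark: indan-1-ones are numbered with the ketone as C1; trione 19 is renumbered so that its methoxy group is at C4 (the neighbouring carbonyl is then C3); 23 and 24 are numbered as naphthalene-1,4-diones.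

**Route**

Step 1
Reactants: 1 3-(3,5-dimethoxyphenyl)propanoic acid
Product: 2 5,7-dimethoxyindan-1-one
Conditions: Eaton's reagent (P2O5 in MeSO3H), 60 °C
Reagents that add atoms: none
Why: Intramolecular Friedel–Crafts acylation; the two ortho positions are equivalent and each is activated by one ortho and one para methoxy group, so a single indanone should form.

Step 2
Reactants: 2 5,7-dimethoxyindan-1-one
Product: 3 5,7-dihydroxyindan-1-one
Conditions: BBr3 (3 equiv), CH2Cl2, −78 °C to rt; H2O
Reagents that add atoms: none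
Why: Lewis-acid cleavage of aryl methyl ethers (BBr3 demethylation), which the aryl ketone tolerates.

Step 3
Reactants: 3 5,7-dihydroxyindan-1-one
Product: 4 7-hydroxy-5-(methoxymethoxy)indan-1-one
Conditions: MOMCl (1.05 equiv), i-Pr2NEt, CH2Cl2, 0 °C
Reagents that add atoms: chloromethyl methyl ether, COCCl
Why: Selective O-alkylation of the free, more acidic C5 hydroxyl para to the carbonyl, while the C7 hydroxyl is held in a hydrogen bond to the C1 carbonyl, as in the 4-O-protection of 2,4-dihydroxyaryl ketones.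

Step 4
Reactants: 4 7-hydroxy-5-(methoxymethoxy)indan-1-one
Product: 5 7-methoxy-5-(methoxymethoxy)indan-1-one
Conditions: MeI, K2CO3, DMF, 50 °C
Reagents that add atoms: iodomethane, CI
Why: Williamson etherification of the chelated phenol under mildly forcing conditions that leave the acetal and the ketone α-position untouched.

Step 5
Reactants: 5 7-methoxy-5-(methoxymethoxy)indan-1-one
Product: 6 7-methoxy-5-(methoxymethoxy)indan-1-ol (racemic)
Conditions: NaBH4, MeOH, 0 °C
Reagents that add atoms: none
Why: Borohydride reduction masks the ketone as a carbinol that survives the organolithium step as its alkoxide; the new centre is formed as a racemate and is removed again in step 7.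

Step 6
Reactants: 6 7-methoxy-5-(methoxymethoxy)indan-1-ol; 7 2,4-dimethoxy-6-methylbenzaldehyde
Product: 9 6-[(2,4-dimethoxy-6-methylphenyl)(hydroxy)methyl]-7-methoxy-5-(methoxymethoxy)indan-1-ol (diastereomer mixture), via dilithiated carbinol 8 (not isolated)
Conditions: n-BuLi (2.3 equiv), TMEDA, THF, −20 °C to 0 °C; then 7, −78 °C to rt; H2O
Reagents that add atoms: none
Why: Directed ortho-metalation; after O–H deprotonation the second equivalent should lithiate C6, the only position flanked by both the methoxy and the methoxymethoxy donors, and the aryllithium adds to the aldehyde, the new carbinol centre being formed unselectively and oxidised in the next step.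

Step 7
Reactants: 9 6-[(2,4-dimethoxy-6-methylphenyl)(hydroxy)methyl]-7-methoxy-5-(methoxymethoxy)indan-1-ol
Product: 10 6-(2,4-dimethoxy-6-methylbenzoyl)-7-methoxy-5-(methoxymethoxy)indan-1-one
Conditions: Dess–Martin periodinane (3 equiv), CH2Cl2, rt
Reagents that add atoms: none
Why: Dess–Martin oxidation converts both benzylic secondary alcohols, including the hindered diaryl carbinol, to ketones without touching the acetal or the electron-rich rings.

Step 8
Reactants: 10 6-(2,4-dimethoxy-6-methylbenzoyl)-7-methoxy-5-(methoxymethoxy)indan-1-one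
Product: 11 6-(2,4-dimethoxy-6-methylbenzoyl)-5-hydroxy-7-methoxyindan-1-one
Conditions: 2 M HCl, MeOH, 50 °C
Reagents that add atoms: none
Why: Acid-catalysed acetal cleavage (methanolysis) removes only the methoxymethyl group and frees the C5 phenol; the methyl ethers and both ketones are stable.

Step 9
Reactants: 11 6-(2,4-dimethoxy-6-methylbenzoyl)-5-hydroxy-7-methoxyindan-1-one
Product: 12 6-(2,4-dimethoxy-6-methylbenzoyl)-7-methoxy-1-oxoindan-5-yl trifluoromethanesulfonate
Conditions: Tf2O (1.1 equiv), pyridine, CH2Cl2, −10 °C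
Reagents that add atoms: trifluoromethanesulfonic anhydride, O=S(=O)(OS(=O)(=O)C(F)(F)F)C(F)(F)F
Why: O-Sulfonylation of the phenol; low temperature and pyridine as the only base should keep the enolisable indanone from giving a vinyl triflate.

Step 10
Reactants: 13 4-methoxy-6-methyl-2H-pyran-2-one
Product: 14 6-(bromomethyl)-4-methoxy-2H-pyran-2-one
Conditions: NBS, (PhCO2)2 (cat.), PhCF3, reflux
Reagents that add atoms: N-bromosuccinimide, O=C1CCC(=O)N1Br
Why: Wohl–Ziegler radical bromination at the C6 methyl, the allylic position of the pyranone.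

Step 11
Reactants: 14 6-(bromomethyl)-4-methoxy-2H-pyran-2-one; 12 6-(2,4-dimethoxy-6-methylbenzoyl)-7-methoxy-1-oxoindan-5-yl trifluoromethanesulfonate
Product: 16 6-(2,4-dimethoxy-6-methylbenzoyl)-7-methoxy-5-[(4-methoxy-2-oxo-2H-pyran-6-yl)methyl]indan-1-one, via (4-methoxy-2-oxo-2H-pyran-6-yl)methylzinc bromide 15 (not isolated)
Conditions: Zn dust, LiCl, THF, 0 °C to rt; then 12, Pd(OAc)2 (3 mol %), SPhos (6 mol %), THF, 50 °C
Reagents that add atoms: none
Why: Zinc insertion into the activated C–Br bond followed by Negishi coupling (oxidative addition of zerovalent palladium into the aryl triflate, transmetalation, reductive elimination at the exocyclic CH2, which keeps the pyranone conjugated); organozinc halides of this benzylic type tolerate aryl ketones.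

Step 12
Reactants: 16 6-(2,4-dimethoxy-6-methylbenzoyl)-7-methoxy-5-[(4-methoxy-2-oxo-2H-pyran-6-yl)methyl]indan-1-one
Product: 19 5-(2,4-dimethoxy-6-methylbenzoyl)-4-methoxy-6-[(4-methoxy-2-oxo-2H-pyran-6-yl)methyl]indane-1,2,3-trione, via indane-1,2-dione 17 (not isolated), via trione hydrate 18 (not isolated)
Conditions: SeO2 (2.3 equiv), dioxane/H2O (20:1), 100 °C; filter; then PhCl, reflux, Dean–Stark
Reagents that add atoms: selenium dioxide, O=[Se]=O
Why: Riley oxidation of the α-methylene and then of the benzylic methylene activated by the new 1,2-dione, as in the preparation of ninhydrins from indan-1-ones; the methylene between rings B and D has no ketone to enolise toward it and should need much hotter conditions, and azeotropic drying converts the gem-diol into the free trione.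

Step 13
Reactants: 19 5-(2,4-dimethoxy-6-methylbenzoyl)-4-methoxy-6-[(4-methoxy-2-oxo-2H-pyran-6-yl)methyl]indane-1,2,3-trione; 20 (trimethylsilyl)diazomethane
Product: 23 6-(2,4-dimethoxy-6-methylbenzoyl)-2-hydroxy-5-methoxy-7-[(4-methoxy-2-oxo-2H-pyran-6-yl)methyl]naphthalene-1,4-dione, via diazonium betaine 21 (not isolated), via 2-trimethylsilyloxy quinone 22 (not isolated)
Conditions: 20 (1.05 equiv, 2 M in hexanes), CH2Cl2, −78 °C to 0 °C; then 1 M HCl, THF
Reagents that add atoms: none
Why: The diazo carbon of 20 adds to the central and most electrophilic carbonyl (C2) of the anhydrous trione to give betaine 21; loss of N2 is coupled to a 1,2-shift of the C3 acyl group (the carbonyl on C3a, ortho to the C4 methoxy) from C2 to the former diazo carbon, which creates the C2–C3 and C3–C4 bonds of the naphthoquinone, after which silicon moves from carbon to the neighbouring oxygen to give silyl enol ether 22, hydrolysed on acidic work-up to 23. The closest known reaction type is the Buchner–Curtius–Schlotterbeck homologation (a Tiffeneau–Demjanov-like shift), known for indane-1,2,3-trione and diazoalkanes, which give 2-hydroxy-1,4-naphthoquinones. Ring C is not closed end to end but arises by enlargement of the five-membered ring to a six-membered one through this 1,2-acyl shift. No stereocentre is formed. The step needs the C3 acyl and not the C1 acyl to migrate: the C3 carbonyl is enriched by the ortho methoxy and the para benzylic substituent, whereas the C1 carbonyl stands para to the aroyl group, so the acyl group better able to carry positive charge in the bridged transition state should shift, which is a bias and not a certainty. The in-flask O-silylation keeps the acidic hydroxyquinone masked from the diazoalkane, and one equivalent at low temperature should limit dipolar addition to the quinone.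

Step 14
Reactants: 23 6-(2,4-dimethoxy-6-methylbenzoyl)-2-hydroxy-5-methoxy-7-[(4-methoxy-2-oxo-2H-pyran-6-yl)methyl]naphthalene-1,4-dione
Product: 24 6-(2,4-dihydroxy-6-methylbenzoyl)-2,5-dihydroxy-7-[(4-hydroxy-2-oxo-2H-pyran-6-yl)methyl]naphthalene-1,4-dione (CNP0158797.0)
Conditions: BBr3 (10 equiv), CH2Cl2, −78 °C to rt; H2O
Reagents that add atoms: none
Why: BBr3 ether cleavage; the two methoxy groups ortho or peri to carbonyls leave through boron chelates, the ring A para ether follows, and boron on the pyranone carbonyl turns its vinylogous ester methyl into a methoxypyrylium-like methyl donor toward bromide.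

**Compound list**

1 | 3-(3,5-dimethoxyphenyl)propanoic acid | OC(=O)CCc1cc(OC)cc(OC)c1 | starting material
2 | 5,7-dimethoxyindan-1-one | O=C1CCc2cc(OC)cc(OC)c12 | intermediate
3 | 5,7-dihydroxyindan-1-one | O=C1CCc2cc(O)cc(O)c12 | intermediate
4 | 7-hydroxy-5-(methoxymethoxy)indan-1-one | O=C1CCc2cc(OCOC)cc(O)c12 | intermediate
5 | 7-methoxy-5-(methoxymethoxy)indan-1-one | O=C1CCc2cc(OCOC)cc(OC)c12 | intermediate
6 | 7-methoxy-5-(methoxymethoxy)indan-1-ol (racemic) | OC1CCc2cc(OCOC)cc(OC)c12 | intermediate
7 | 2,4-dimethoxy-6-methylbenzaldehyde | Cc1cc(OC)cc(OC)c1C=O | starting material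
8 | lithium 6-lithio-7-methoxy-5-(methoxymethoxy)indan-1-olate | [Li]OC1CCc2cc(OCOC)c([Li])c(OC)c12 | intermediate (not isolated)
9 | 6-[(2,4-dimethoxy-6-methylphenyl)(hydroxy)methyl]-7-methoxy-5-(methoxymethoxy)indan-1-ol (diastereomer mixture) | OC1CCc2cc(OCOC)c(C(O)c3c(C)cc(OC)cc3OC)c(OC)c12 | intermediate
10 | 6-(2,4-dimethoxy-6-methylbenzoyl)-7-methoxy-5-(methoxymethoxy)indan-1-one | O=C1CCc2cc(OCOC)c(C(=O)c3c(C)cc(OC)cc3OC)c(OC)c12 | intermediate
11 | 6-(2,4-dimethoxy-6-methylbenzoyl)-5-hydroxy-7-methoxyindan-1-one | O=C1CCc2cc(O)c(C(=O)c3c(C)cc(OC)cc3OC)c(OC)c12 | intermediate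
12 | 6-(2,4-dimethoxy-6-methylbenzoyl)-7-methoxy-1-oxoindan-5-yl trifluoromethanesulfonate | O=C1CCc2cc(OS(=O)(=O)C(F)(F)F)c(C(=O)c3c(C)cc(OC)cc3OC)c(OC)c12 | intermediate
13 | 4-methoxy-6-methyl-2H-pyran-2-one | COc1cc(C)oc(=O)c1 | starting material
14 | 6-(bromomethyl)-4-methoxy-2H-pyran-2-one | COc1cc(CBr)oc(=O)c1 | intermediate
15 | (4-methoxy-2-oxo-2H-pyran-6-yl)methylzinc bromide | COc1cc(C[Zn]Br)oc(=O)c1 | intermediate (not isolated)
16 | 6-(2,4-dimethoxy-6-methylbenzoyl)-7-methoxy-5-[(4-methoxy-2-oxo-2H-pyran-6-yl)methyl]indan-1-one | O=C1CCc2cc(Cc3cc(OC)cc(=O)o3)c(C(=O)c3c(C)cc(OC)cc3OC)c(OC)c12 | intermediate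
17 | 6-(2,4-dimethoxy-6-methylbenzoyl)-7-methoxy-5-[(4-methoxy-2-oxo-2H-pyran-6-yl)methyl]indane-1,2-dione | O=C1C(=O)Cc2cc(Cc3cc(OC)cc(=O)o3)c(C(=O)c3c(C)cc(OC)cc3OC)c(OC)c12 | intermediate (not isolated)
18 | 5-(2,4-dimethoxy-6-methylbenzoyl)-2,2-dihydroxy-4-methoxy-6-[(4-methoxy-2-oxo-2H-pyran-6-yl)methyl]indane-1,3-dione | O=C1c2c(OC)c(C(=O)c3c(C)cc(OC)cc3OC)c(Cc3cc(OC)cc(=O)o3)cc2C(=O)C1(O)O | intermediate (not isolated)
19 | 5-(2,4-dimethoxy-6-methylbenzoyl)-4-methoxy-6-[(4-methoxy-2-oxo-2H-pyran-6-yl)methyl]indane-1,2,3-trione | O=C1C(=O)C(=O)c2cc(Cc3cc(OC)cc(=O)o3)c(C(=O)c3c(C)cc(OC)cc3OC)c(OC)c12 | intermediate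
20 | (trimethylsilyl)diazomethane | C[Si](C)(C)C=[N+]=[N-] | starting material
21 | C2 adduct of 19 and 20 (2-oxido-2-[diazonio(trimethylsilyl)methyl]indane-1,3-dione betaine) | C[Si](C)(C)C([N+]#N)C1([O-])C(=O)c2cc(Cc3cc(OC)cc(=O)o3)c(C(=O)c3c(C)cc(OC)cc3OC)c(OC)c2C1=O | intermediate (not isolated)
22 | 6-(2,4-dimethoxy-6-methylbenzoyl)-5-methoxy-7-[(4-methoxy-2-oxo-2H-pyran-6-yl)methyl]-2-(trimethylsilyloxy)naphthalene-1,4-dione | Cc1cc(OC)cc(OC)c1C(=O)c1c(Cc2cc(OC)cc(=O)o2)cc2c(c1OC)C(=O)C=C(O[Si](C)(C)C)C2=O | intermediate (not isolated)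
23 | 6-(2,4-dimethoxy-6-methylbenzoyl)-2-hydroxy-5-methoxy-7-[(4-methoxy-2-oxo-2H-pyran-6-yl)methyl]naphthalene-1,4-dione | Cc1cc(OC)cc(OC)c1C(=O)c1c(Cc2cc(OC)cc(=O)o2)cc2c(c1OC)C(=O)C=C(O)C2=O | intermediate
24 | 6-(2,4-dihydroxy-6-methylbenzoyl)-2,5-dihydroxy-7-[(4-hydroxy-2-oxo-2H-pyran-6-yl)methyl]naphthalene-1,4-dione (CNP0158797.0) | Cc1cc(O)cc(O)c1C(=O)c1c(Cc2cc(O)cc(=O)o2)cc2c(c1O)C(=O)C=C(O)C2=O | target

**Step count**

Total steps: 14. Longest linear sequence: 13 (steps 1–9 and 11–14; step 10 is the side branch to ring D).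

**Steps most likely to fail**

1. Step 13. The 1,2-shift may be taken partly or mainly by the C1 acyl group, which would place the new methine next to C1 and give the 3-hydroxy isomer. Excess diazoalkane may also add across the quinone double bond. The fallback inverts the electronic bias by turning the peri donor into an acceptor; it sets out from 16 and comes back to the route at 24. BCl3 (1.2 equiv, CH2Cl2, −78 °C) should cleave first the C7 methyl ether, which is held between two carbonyl groups and coplanar with the indanone carbonyl, giving 6-(2,4-dimethoxy-6-methylbenzoyl)-7-hydroxy-5-[(4-methoxy-2-oxo-2H-pyran-6-yl)methyl]indan-1-one F1. Acetylation (Ac2O, pyridine, DMAP) gives 6-(2,4-dimethoxy-6-methylbenzoyl)-5-[(4-methoxy-2-oxo-2H-pyran-6-yl)methyl]-3-oxoindan-4-yl acetate F2. Oxidation and drying as in step 12 give 5-(2,4-dimethoxy-6-methylbenzoyl)-6-[(4-methoxy-2-oxo-2H-pyran-6-yl)methyl]-1,2,3-trioxoindan-4-yl acetate F3, in which the carbonyl beside the acetoxy group is now the electron-poorer one. Ring enlargement with 20 as in step 13 should then give 6-(2,4-dimethoxy-6-methylbenzoyl)-2-hydroxy-7-[(4-methoxy-2-oxo-2H-pyran-6-yl)methyl]-1,4-dioxonaphthalen-5-yl acetate F4. BBr3 followed by aqueous work-up cleaves the three remaining methyl ethers and the acetate to give 24.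

2. Step 12. Under the forcing double oxidation, selenium dioxide may also attack the methylene between rings B and D or the electron-rich ring A, or stop at the 1,2-dione. The fallback avoids an oxidant for the ring carbons; it sets out from 16 and comes back at 19 through 18. Condensation with two equivalents of N,N-dimethyl-4-nitrosoaniline (cat. piperidine, EtOH, 60 °C; Ehrlich–Sachs condensation, a classical way from indan-1-ones to indanetrione hydrates) should give 2,3-bis{[4-(dimethylamino)phenyl]imino}-6-(2,4-dimethoxy-6-methylbenzoyl)-7-methoxy-5-[(4-methoxy-2-oxo-2H-pyran-6-yl)methyl]indan-1-one F5. Dilute H2SO4 hydrolyses both imines to hydrate 18, which is dried to 19 as in step 12.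

3. Step 11. The zinc dienolate may add to or deprotonate the indanone, or homocouple, faster than it transmetalates to the hindered arylpalladium. The fallback reverses the polarity of the coupling; it sets out from 12 and comes back at 16. Miyaura borylation (B2pin2, KOAc, Pd(dppf)Cl2, dioxane, 90 °C) gives 6-(2,4-dimethoxy-6-methylbenzoyl)-7-methoxy-5-(4,4,5,5-tetramethyl-1,3,2-dioxaborolan-2-yl)indan-1-one F6. Suzuki–Miyaura coupling of F6 with bromide 14 (Pd(PPh3)4, K3PO4, dioxane/H2O, 60 °C) gives 16.

**Further compounds**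

F1 | step 13 | 6-(2,4-dimethoxy-6-methylbenzoyl)-7-hydroxy-5-[(4-methoxy-2-oxo-2H-pyran-6-yl)methyl]indan-1-one | O=C1CCc2cc(Cc3cc(OC)cc(=O)o3)c(C(=O)c3c(C)cc(OC)cc3OC)c(O)c12
F2 | step 13 | 6-(2,4-dimethoxy-6-methylbenzoyl)-5-[(4-methoxy-2-oxo-2H-pyran-6-yl)methyl]-3-oxoindan-4-yl acetate | O=C1CCc2cc(Cc3cc(OC)cc(=O)o3)c(C(=O)c3c(C)cc(OC)cc3OC)c(OC(C)=O)c12
F3 | step 13 | 5-(2,4-dimethoxy-6-methylbenzoyl)-6-[(4-methoxy-2-oxo-2H-pyran-6-yl)methyl]-1,2,3-trioxoindan-4-yl acetate | O=C1C(=O)C(=O)c2cc(Cc3cc(OC)cc(=O)o3)c(C(=O)c3c(C)cc(OC)cc3OC)c(OC(C)=O)c12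
F4 | step 13 | 6-(2,4-dimethoxy-6-methylbenzoyl)-2-hydroxy-7-[(4-methoxy-2-oxo-2H-pyran-6-yl)methyl]-1,4-dioxonaphthalen-5-yl acetate | Cc1cc(OC)cc(OC)c1C(=O)c1c(Cc2cc(OC)cc(=O)o2)cc2c(c1OC(C)=O)C(=O)C=C(O)C2=O
F5 | step 12 | 2,3-bis{[4-(dimethylamino)phenyl]imino}-6-(2,4-dimethoxy-6-methylbenzoyl)-7-methoxy-5-[(4-methoxy-2-oxo-2H-pyran-6-yl)methyl]indan-1-one | O=C1C(=Nc3ccc(cc3)N(C)C)C(=Nc4ccc(cc4)N(C)C)c2cc(Cc5cc(OC)cc(=O)o5)c(C(=O)c6c(C)cc(OC)cc6OC)c(OC)c12
F6 | step 11 | 6-(2,4-dimethoxy-6-methylbenzoyl)-7-methoxy-5-(4,4,5,5-tetramethyl-1,3,2-dioxaborolan-2-yl)indan-1-one | O=C1CCc2cc(B3OC(C)(C)C(C)(C)O3)c(C(=O)c3c(C)cc(OC)cc3OC)c(OC)c12
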